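**Retrosynthetic overview**

1. The strategy rests on ring B (C1'–C6'), which hangs on C7' at oxolane C4 and carries its only free hydroxyl at C3' beside methoxy groups at C4' and C5'. A 3,4-dimethoxyfuran leaves exactly this pattern when annulated onto an alkyne, so ring B is cut at C1'–C6' and C2'–C3' (furan/ynone [4+2], then opening of the oxygen bridge to the C3' phenol). C7' is carried as a ketone and reduced to CH2 afterwards.
2. The ynone (C7'=O on C4) comes from the C7' aldehyde, and this from 9-BBN hydroboration of a 4-methyleneoxolane, which sets C4 cis to C9.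
3. The oxolane comes from a 5-exo-dig radical cyclisation of an epoxy propargyl ether (C3–C4 bond, C3 trans to C2). Its precursor is the (R)-aryl vinyl carbinol (C2, by kinetic resolution) made from 3,4,5-trimethoxybenzaldehyde.
4. Ring order: ring A is purchased, the oxolane ring is closed in step 5, ring B is built in step 11.

Key step: step 11

Assumption: 3,4-dimethoxyfuran is taken as a purchasable diene; the oxolane is numbered O1, C2 (ring A), C3 (bears C9), C4 (bears C7'), C5 throughout, and where a CIP letter changes between intermediates this reflects a change in substituent priorities, never an inversion.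

**Route**

Step 1
Reactants: 1 3,4,5-trimethoxybenzaldehyde; 2 vinylmagnesium bromide
Product: 3 rac-1-(3,4,5-trimethoxyphenyl)prop-2-en-1-ol
Conditions: THF, −78 → 0 °C; aq. NH4Cl
Reagents that add atoms: none
Why: Grignard 1,2-addition to a non-enolisable aryl aldehyde gives the aryl vinyl carbinol as a racemate, which is resolved in step 2.

Step 2
Reactants: 3 rac-1-(3,4,5-trimethoxyphenyl)prop-2-en-1-ol
Product: 4 (R)-1-(3,4,5-trimethoxyphenyl)prop-2-en-1-ol
Conditions: Ti(OiPr)4 (0.2 equiv), D-(−)-DIPT (0.25 equiv), t-BuOOH (0.6 equiv), 4 Å MS, CH2Cl2, −20 °C; unreacted alcohol recovered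
Reagents that add atoms: none
Why: Sharpless kinetic resolution of a secondary allylic alcohol: with the D-(−)-tartrate catalyst the (S)-carbinol should be epoxidised fast, so the (R)-carbinol (the future C2) is left in high enantiomeric purity once conversion passes one half.

Step 3
Reactants: 4 (R)-1-(3,4,5-trimethoxyphenyl)prop-2-en-1-ol; 5 propargyl bromide
Product: 6 5-[(1R)-1-(prop-2-yn-1-yloxy)prop-2-en-1-yl]-1,2,3-trimethoxybenzene
Conditions: NaH, Bu4NI (cat.), THF, 0 °C → rt
Reagents that add atoms: none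
Why: Williamson etherification of the sodium alkoxide with an unhindered propargylic bromide forms the O1–C5 bond without touching the C2 stereocentre.

Step 4
Reactants: 6 5-[(1R)-1-(prop-2-yn-1-yloxy)prop-2-en-1-yl]-1,2,3-trimethoxybenzene
Product: 7 2-[(S)-(prop-2-yn-1-yloxy)(3,4,5-trimethoxyphenyl)methyl]oxirane (both epimers at the oxirane carbon)
Conditions: mCPBA, NaHCO3, CH2Cl2, 0 °C → rt
Reagents that add atoms: mCPBA, OOC(=O)c1cccc(Cl)c1
Why: Prilezhaev epoxidation takes the alkene in preference to the far less reactive terminal alkyne; the epimer mixture at the oxirane carbon is harmless because that carbon becomes a planar radical in step 5.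

Step 5
Reactants: 7 2-[(S)-(prop-2-yn-1-yloxy)(3,4,5-trimethoxyphenyl)methyl]oxirane
Product: 8 [(2R,3S)-4-methylidene-2-(3,4,5-trimethoxyphenyl)oxolan-3-yl]methanol
Conditions: Cp2TiCl2 (2.2 equiv), Zn dust, THF, rt, the green Cp2TiCl solution added dropwise to 7; aq. NaH2PO4
Reagents that add atoms: none
Why: Nugent–RajanBabu epoxide-opening radical cyclisation: Cp2TiCl (trivalent titanium) opens the oxirane to the secondary C3 radical, which closes 5-exo-dig onto the alkyne (C3–C4 bond) and the vinyl radical is quenched by hydrogen; a chair-like transition state with the C2 aryl and the C3 CH2O–Ti arm both pseudo-equatorial should set C3 trans to C2.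

Step 6
Reactants: 8 [(2R,3S)-4-methylidene-2-(3,4,5-trimethoxyphenyl)oxolan-3-yl]methanol
Product: 9 tert-butyl(dimethyl){[(2R,3S)-4-methylidene-2-(3,4,5-trimethoxyphenyl)oxolan-3-yl]methoxy}silane
Conditions: TBSCl, imidazole, DMF, 0 °C → rt
Reagents that add atoms: TBSCl, CC(C)(C)[Si](C)(C)Cl
Why: Standard silylation of the primary C9 alcohol, which masks it through the oxidations, the acid step and the ketone stage.

Step 7
Reactants: 9 tert-butyl(dimethyl){[(2R,3S)-4-methylidene-2-(3,4,5-trimethoxyphenyl)oxolan-3-yl]methoxy}silane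
Product: 11 [(3R,4S,5R)-4-({[tert-butyl(dimethyl)silyl]oxy}methyl)-5-(3,4,5-trimethoxyphenyl)oxolan-3-yl]methanol, via B-alkyl-9-BBN adduct 10 (not isolated)
Conditions: 9-BBN (0.5 M in THF), THF, 0 °C → rt; then aq. NaOH, 30% H2O2, 0 °C
Reagents that add atoms: hydrogen peroxide, OO
Why: Anti-Markovnikov syn hydroboration–oxidation: the bulky borane should approach the exocyclic alkene from the ring face opposite the adjacent C3 CH2OTBS group, so hydrogen goes onto C4 from that face and the C7' arm ends up cis to C9, as the target requires.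

Step 8
Reactants: 11 [(3R,4S,5R)-4-({[tert-butyl(dimethyl)silyl]oxy}methyl)-5-(3,4,5-trimethoxyphenyl)oxolan-3-yl]methanol
Product: 12 (3S,4S,5R)-4-({[tert-butyl(dimethyl)silyl]oxy}methyl)-5-(3,4,5-trimethoxyphenyl)oxolane-3-carbaldehyde
Conditions: Dess–Martin periodinane, NaHCO3, CH2Cl2, 0 °C; used crude
Reagents that add atoms: none
Why: Dess–Martin oxidation is neutral and fast at low temperature, so the C7' aldehyde should form without enolisation of the cis-configured α-stereocentre C4.

Step 9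
Reactants: 12 (3S,4S,5R)-4-({[tert-butyl(dimethyl)silyl]oxy}methyl)-5-(3,4,5-trimethoxyphenyl)oxolane-3-carbaldehyde; 13 ethynylmagnesium bromide
Product: 14 1-[(3S,4S,5R)-4-({[tert-butyl(dimethyl)silyl]oxy}methyl)-5-(3,4,5-trimethoxyphenyl)oxolan-3-yl]prop-2-yn-1-ol (both epimers at C7')
Conditions: THF, −78 °C; aq. NH4Cl
Reagents that add atoms: none
Why: Grignard 1,2-addition of the weakly basic acetylide at low temperature outruns enolisation; the C7' epimers converge in step 10.

Step 10
Reactants: 14 1-[(3S,4S,5R)-4-({[tert-butyl(dimethyl)silyl]oxy}methyl)-5-(3,4,5-trimethoxyphenyl)oxolan-3-yl]prop-2-yn-1-ol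
Product: 15 1-[(3S,4S,5R)-4-({[tert-butyl(dimethyl)silyl]oxy}methyl)-5-(3,4,5-trimethoxyphenyl)oxolan-3-yl]prop-2-yn-1-one
Conditions: Dess–Martin periodinane, NaHCO3, CH2Cl2, 0 °C → rt
Reagents that add atoms: none
Why: Dess–Martin oxidation of the propargylic alcohol gives the terminal ynone under non-basic conditions that leave C4 and the silyl ether alone.

Step 11
Reactants: 15 1-[(3S,4S,5R)-4-({[tert-butyl(dimethyl)silyl]oxy}methyl)-5-(3,4,5-trimethoxyphenyl)oxolan-3-yl]prop-2-yn-1-one; 16 3,4-dimethoxyfuran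
Product: 18 [(3S,4S,5R)-4-({[tert-butyl(dimethyl)silyl]oxy}methyl)-5-(3,4,5-trimethoxyphenyl)oxolan-3-yl](3-hydroxy-4,5-dimethoxyphenyl)methanone, via oxanorbornadiene cycloadduct 17 (not isolated)
Conditions: 16 (3 equiv), PhMe, 45 °C, dark; concentrate; then PPTS (0.2 equiv), CH2Cl2, 0 °C; aq. NaHCO3
Reagents that add atoms: none
Why: The electron-rich furan 16 adds suprafacially through its 2,5-carbons to the electron-poor triple bond of 15 in a concerted [4+2] cycloaddition, forming C2'–C3' and C1'–C6' and giving the 7-oxanorbornadiene 17; this is the known furan–alkyne Diels–Alder/acid isomerisation route to phenols. Ring B is therefore closed by an intermolecular cycloaddition that makes both ring bonds at once, and because 16 is symmetrical the cycloaddition has no regiochemistry to control. The two bridgehead stereocentres of 17 are transient and vanish on aromatisation, so no new stereocentre remains and the bridgehead diastereomer mixture does not matter. On mild protonation the bridging oxygen should leave C6' and not C3', because that cyclohexadienyl cation spreads its charge over C6', C2' and the methoxy-bearing C4' and keeps it off the acyl-bearing C1'; loss of the C3' proton then gives the C3' phenol next to the C4' and C5' methoxy groups. The step needs two selectivities: the direction of bridge opening, which the C7' carbonyl secures, and retention at C4, which is protected by a neutral thermal cycloaddition followed by a weak acid in an aprotic solvent at 0 °C, conditions that should also spare the silyl ether and the benzylic C2–O1 bond.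

Step 12
Reactants: 18 [(3S,4S,5R)-4-({[tert-butyl(dimethyl)silyl]oxy}methyl)-5-(3,4,5-trimethoxyphenyl)oxolan-3-yl](3-hydroxy-4,5-dimethoxyphenyl)methanone
Product: 19 N'-{[(3R,4S,5R)-4-({[tert-butyl(dimethyl)silyl]oxy}methyl)-5-(3,4,5-trimethoxyphenyl)oxolan-3-yl](3-hydroxy-4,5-dimethoxyphenyl)methylidene}-4-methylbenzenesulfonohydrazide
Conditions: TsNHNH2 (1.3 equiv), 4 Å MS, MeOH–THF, 50 °C
Reagents that add atoms: p-toluenesulfonyl hydrazide, Cc1ccc(cc1)S(=O)(=O)NN
Why: Condensation of the aryl ketone with tosylhydrazide without added acid should give the hydrazone while keeping the silyl ether and limiting enolisation at C4.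

Step 13
Reactants: 19 N'-{[(3R,4S,5R)-4-({[tert-butyl(dimethyl)silyl]oxy}methyl)-5-(3,4,5-trimethoxyphenyl)oxolan-3-yl](3-hydroxy-4,5-dimethoxyphenyl)methylidene}-4-methylbenzenesulfonohydrazide
Product: 22 5-{[(3S,4S,5R)-4-({[tert-butyl(dimethyl)silyl]oxy}methyl)-5-(3,4,5-trimethoxyphenyl)oxolan-3-yl]methyl}-2,3-dimethoxyphenol, via N-alkyl tosylhydrazine 20 (not isolated), via alkyl diazene 21 (not isolated)
Conditions: catecholborane (3 equiv), CHCl3, 0 °C → rt; then NaOAc·3H2O, reflux
Reagents that add atoms: none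
Why: Caglioti-type reductive deoxygenation: catecholborane adds hydride to the C=N bond, acetate-promoted loss of sulfinate gives the diazene and this expels N2 to leave C7' as CH2, with no cationic or basic intermediate that could touch C4, C2 or ring A.

Step 14
Reactants: 22 5-{[(3S,4S,5R)-4-({[tert-butyl(dimethyl)silyl]oxy}methyl)-5-(3,4,5-trimethoxyphenyl)oxolan-3-yl]methyl}-2,3-dimethoxyphenol
Product: 23 5-{[(3S,4S,5R)-4-(hydroxymethyl)-5-(3,4,5-trimethoxyphenyl)oxolan-3-yl]methyl}-2,3-dimethoxyphenol (CNP0121704.1)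
Conditions: TBAF, THF, 0 °C → rt; aq. NH4Cl
Reagents that add atoms: none
Why: Fluoride cleavage of the primary silyl ether frees the C9 alcohol under conditions that do not affect the three stereocentres.

**Compound list**

1 | 3,4,5-trimethoxybenzaldehyde | COc1cc(C=O)cc(OC)c1OC | starting material
2 | vinylmagnesium bromide | C=C[Mg]Br | starting material
3 | rac-1-(3,4,5-trimethoxyphenyl)prop-2-en-1-ol | OC(C=C)c1cc(OC)c(OC)c(OC)c1 | intermediate
4 | (R)-1-(3,4,5-trimethoxyphenyl)prop-2-en-1-ol | O[C@@H](c1cc(OC)c(OC)c(OC)c1)C=C | intermediate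
5 | propargyl bromide (3-bromoprop-1-yne) | C#CCBr | starting material
6 | 5-[(1R)-1-(prop-2-yn-1-yloxy)prop-2-en-1-yl]-1,2,3-trimethoxybenzene | C#CCO[C@@H](c1cc(OC)c(OC)c(OC)c1)C=C | intermediate
7 | 2-[(S)-(prop-2-yn-1-yloxy)(3,4,5-trimethoxyphenyl)methyl]oxirane, both epimers at the oxirane carbon | C#CCO[C@@H](c1cc(OC)c(OC)c(OC)c1)C1CO1 | intermediate
8 | [(2R,3S)-4-methylidene-2-(3,4,5-trimethoxyphenyl)oxolan-3-yl]methanol (aryl and CH2OH trans) | C=C1CO[C@@H](c2cc(OC)c(OC)c(OC)c2)[C@@H]1CO | intermediate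
9 | tert-butyl(dimethyl){[(2R,3S)-4-methylidene-2-(3,4,5-trimethoxyphenyl)oxolan-3-yl]methoxy}silane | C=C1CO[C@@H](c2cc(OC)c(OC)c(OC)c2)[C@@H]1CO[Si](C)(C)C(C)(C)C | intermediate
10 | 9-{[(3S,4S,5R)-4-({[tert-butyl(dimethyl)silyl]oxy}methyl)-5-(3,4,5-trimethoxyphenyl)oxolan-3-yl]methyl}-9-borabicyclo[3.3.1]nonane | C(B1C2CCCC1CCC2)[C@@H]3CO[C@@H](c4cc(OC)c(OC)c(OC)c4)[C@@H]3CO[Si](C)(C)C(C)(C)C | intermediate (not isolated)
11 | [(3R,4S,5R)-4-({[tert-butyl(dimethyl)silyl]oxy}methyl)-5-(3,4,5-trimethoxyphenyl)oxolan-3-yl]methanol (CH2OH and CH2OTBS cis) | OC[C@@H]1CO[C@@H](c2cc(OC)c(OC)c(OC)c2)[C@@H]1CO[Si](C)(C)C(C)(C)C | intermediate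
12 | (3S,4S,5R)-4-({[tert-butyl(dimethyl)silyl]oxy}methyl)-5-(3,4,5-trimethoxyphenyl)oxolane-3-carbaldehyde | O=C[C@@H]1CO[C@@H](c2cc(OC)c(OC)c(OC)c2)[C@@H]1CO[Si](C)(C)C(C)(C)C | intermediate
13 | ethynylmagnesium bromide | C#C[Mg]Br | starting material
14 | 1-[(3S,4S,5R)-4-({[tert-butyl(dimethyl)silyl]oxy}methyl)-5-(3,4,5-trimethoxyphenyl)oxolan-3-yl]prop-2-yn-1-ol, both carbinol epimers | C#CC(O)[C@@H]1CO[C@@H](c2cc(OC)c(OC)c(OC)c2)[C@@H]1CO[Si](C)(C)C(C)(C)C | intermediate
15 | 1-[(3S,4S,5R)-4-({[tert-butyl(dimethyl)silyl]oxy}methyl)-5-(3,4,5-trimethoxyphenyl)oxolan-3-yl]prop-2-yn-1-one (key-step precursor) | C#CC(=O)[C@@H]1CO[C@@H](c2cc(OC)c(OC)c(OC)c2)[C@@H]1CO[Si](C)(C)C(C)(C)C | intermediate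
16 | 3,4-dimethoxyfuran | COc1cocc1OC | starting material
17 | [(3S,4S,5R)-4-({[tert-butyl(dimethyl)silyl]oxy}methyl)-5-(3,4,5-trimethoxyphenyl)oxolan-3-yl](5,6-dimethoxy-7-oxabicyclo[2.2.1]hepta-2,5-dien-2-yl)methanone, both bridgehead diastereomers | O1C2C(OC)=C(OC)C1C=C2C(=O)[C@@H]3CO[C@@H](c4cc(OC)c(OC)c(OC)c4)[C@@H]3CO[Si](C)(C)C(C)(C)C | intermediate (not isolated)
18 | [(3S,4S,5R)-4-({[tert-butyl(dimethyl)silyl]oxy}methyl)-5-(3,4,5-trimethoxyphenyl)oxolan-3-yl](3-hydroxy-4,5-dimethoxyphenyl)methanone (key-step product) | COc1cc(C(=O)[C@@H]2CO[C@@H](c3cc(OC)c(OC)c(OC)c3)[C@@H]2CO[Si](C)(C)C(C)(C)C)cc(O)c1OC | intermediate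
19 | N'-{[(3R,4S,5R)-4-({[tert-butyl(dimethyl)silyl]oxy}methyl)-5-(3,4,5-trimethoxyphenyl)oxolan-3-yl](3-hydroxy-4,5-dimethoxyphenyl)methylidene}-4-methylbenzenesulfonohydrazide | COc1cc(C(=NNS(=O)(=O)c2ccc(C)cc2)[C@@H]2CO[C@@H](c3cc(OC)c(OC)c(OC)c3)[C@@H]2CO[Si](C)(C)C(C)(C)C)cc(O)c1OC | intermediate
20 | N'-{[(3R,4S,5R)-4-({[tert-butyl(dimethyl)silyl]oxy}methyl)-5-(3,4,5-trimethoxyphenyl)oxolan-3-yl](3-hydroxy-4,5-dimethoxyphenyl)methyl}-4-methylbenzenesulfonohydrazide, both C7' epimers | COc1cc(C(NNS(=O)(=O)c2ccc(C)cc2)[C@@H]2CO[C@@H](c3cc(OC)c(OC)c(OC)c3)[C@@H]2CO[Si](C)(C)C(C)(C)C)cc(O)c1OC | intermediate (not isolated)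
21 | 5-{[(3R,4S,5R)-4-({[tert-butyl(dimethyl)silyl]oxy}methyl)-5-(3,4,5-trimethoxyphenyl)oxolan-3-yl](diazenyl)methyl}-2,3-dimethoxyphenol, both C7' epimers | COc1cc(C(N=N)[C@@H]2CO[C@@H](c3cc(OC)c(OC)c(OC)c3)[C@@H]2CO[Si](C)(C)C(C)(C)C)cc(O)c1OC | intermediate (not isolated)
22 | 5-{[(3S,4S,5R)-4-({[tert-butyl(dimethyl)silyl]oxy}methyl)-5-(3,4,5-trimethoxyphenyl)oxolan-3-yl]methyl}-2,3-dimethoxyphenol | COc1cc(C[C@@H]2CO[C@@H](c3cc(OC)c(OC)c(OC)c3)[C@@H]2CO[Si](C)(C)C(C)(C)C)cc(O)c1OC | intermediate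
23 | 5-{[(3S,4S,5R)-4-(hydroxymethyl)-5-(3,4,5-trimethoxyphenyl)oxolan-3-yl]methyl}-2,3-dimethoxyphenol (aryl trans to CH2OH, CH2OH cis to the benzyl group) | COc1cc(C[C@@H]2CO[C@@H](c3cc(OC)c(OC)c(OC)c3)[C@@H]2CO)cc(O)c1OC | target

**Totals**

Total step count: 14. Longest linear sequence: 14 steps (1 → 23).

**Steps most likely to fail**

Step 11 (key step). The furan may attack the ynone as a carbon nucleophile (conjugate addition through its C2) instead of cycloadding, or the cycloadduct may revert on concentration. The bridge may also open partly toward the C3' cation and give the ortho-hydroxy ketone. C4 may enolise toward the all-trans isomer, and the silyl ether may be lost so that O9 closes onto C7'. The fallback attaches ring B ready-made and never places a carbonyl next to C4. It sets out from alkene 9, which is hydroborated with 9-BBN to borane 10 as in step 7. Borane 10 would then be coupled in a B-alkyl Suzuki–Miyaura reaction (Pd(dppf)Cl2, aq. K3PO4, DMF–THF, 60 °C) with (5-bromo-2,3-dimethoxyphenoxy)(tert-butyl)dimethylsilane F1, made from purchasable 5-bromo-2,3-dimethoxyphenol with TBSCl and imidazole. This should give the bis-silyl ether of the target F2, and TBAF in THF then removes both silyl groups, so the route is rejoined at target 23.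

Step 12. Condensation at the hindered, electron-rich aryl ketone may be slow, and forcing it with heat or acid invites ene-hydrazine tautomerism that scrambles C4, or loss of the silyl ether. The fallback is a radical deoxygenation that sets out from ketone 18. The phenol is silylated (TBSCl, imidazole, DMF) to the aryl silyl ether ketone F3, and the ketone is reduced with LiBH4 in THF at 0 °C to the benzylic carbinol F4 (both C7' epimers). This is converted with phenyl chlorothionoformate, DMAP and pyridine in CH2Cl2 into the O-phenyl thionocarbonate F5. Barton–McCombie reduction (Bu3SnH, AIBN, PhMe, 90 °C) through the benzylic C7' radical should give the bis-silyl ether F2, and TBAF returns the route at target 23.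

Step 5. The β-titanoxy C3 radical may be intercepted by a second Cp2TiCl before it cyclises and then lose titanium oxide by β-elimination, a net deoxygenation back to alkene 6. Ring closure may also discriminate poorly between the two faces at C3. The fallback generates the same carbon radical without titanium and sets out from enyne ether 6. Dihydroxylation of the vinyl group (OsO4 cat., NMO, acetone–water) gives the diol F6 (both epimers at the secondary carbinol). Selective silylation of the primary hydroxyl (TBSCl, imidazole, CH2Cl2, −20 °C) gives the secondary alcohol F7, and 1,1'-thiocarbonyldiimidazole (THF, 60 °C) gives the imidazole-1-carbothioate F8. Slow addition of Bu3SnH and AIBN in PhMe at 90 °C should release the C3 radical, which closes 5-exo-dig through the same chair-like transition state, and the route is rejoined at silyl ether 9.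

**Further compounds**

F1 | step 11 | (5-bromo-2,3-dimethoxyphenoxy)(tert-butyl)dimethylsilane | COc1cc(Br)cc(O[Si](C)(C)C(C)(C)C)c1OC
F2 | step 11 | tert-butyl{5-[((3S,4S,5R)-4-({[tert-butyl(dimethyl)silyl]oxy}methyl)-5-(3,4,5-trimethoxyphenyl)oxolan-3-yl)methyl]-2,3-dimethoxyphenoxy}dimethylsilane | COc1cc(C[C@@H]2CO[C@@H](c3cc(OC)c(OC)c(OC)c3)[C@@H]2CO[Si](C)(C)C(C)(C)C)cc(O[Si](C)(C)C(C)(C)C)c1OC
F3 | step 12 | [(3S,4S,5R)-4-({[tert-butyl(dimethyl)silyl]oxy}methyl)-5-(3,4,5-trimethoxyphenyl)oxolan-3-yl](3-{[tert-butyl(dimethyl)silyl]oxy}-4,5-dimethoxyphenyl)methanone | COc1cc(C(=O)[C@@H]2CO[C@@H](c3cc(OC)c(OC)c(OC)c3)[C@@H]2CO[Si](C)(C)C(C)(C)C)cc(O[Si](C)(C)C(C)(C)C)c1OC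
F4 | step 12 | [(3S,4S,5R)-4-({[tert-butyl(dimethyl)silyl]oxy}methyl)-5-(3,4,5-trimethoxyphenyl)oxolan-3-yl](3-{[tert-butyl(dimethyl)silyl]oxy}-4,5-dimethoxyphenyl)methanol, both carbinol epimers | COc1cc(C(O)[C@@H]2CO[C@@H](c3cc(OC)c(OC)c(OC)c3)[C@@H]2CO[Si](C)(C)C(C)(C)C)cc(O[Si](C)(C)C(C)(C)C)c1OC
F5 | step 12 | O-{[(3S,4S,5R)-4-({[tert-butyl(dimethyl)silyl]oxy}methyl)-5-(3,4,5-trimethoxyphenyl)oxolan-3-yl](3-{[tert-butyl(dimethyl)silyl]oxy}-4,5-dimethoxyphenyl)methyl} O-phenyl carbonothioate | COc1cc(C(OC(=S)Oc4ccccc4)[C@@H]2CO[C@@H](c3cc(OC)c(OC)c(OC)c3)[C@@H]2CO[Si](C)(C)C(C)(C)C)cc(O[Si](C)(C)C(C)(C)C)c1OC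
F6 | step 5 | (3S)-3-(prop-2-yn-1-yloxy)-3-(3,4,5-trimethoxyphenyl)propane-1,2-diol, both epimers at C2 | C#CCO[C@@H](c1cc(OC)c(OC)c(OC)c1)C(O)CO
F7 | step 5 | (1S)-3-{[tert-butyl(dimethyl)silyl]oxy}-1-(prop-2-yn-1-yloxy)-1-(3,4,5-trimethoxyphenyl)propan-2-ol, both epimers at C2 | C#CCO[C@@H](c1cc(OC)c(OC)c(OC)c1)C(O)CO[Si](C)(C)C(C)(C)C
F8 | step 5 | O-[(1S)-3-{[tert-butyl(dimethyl)silyl]oxy}-1-(prop-2-yn-1-yloxy)-1-(3,4,5-trimethoxyphenyl)propan-2-yl] 1H-imidazole-1-carbothioate, both epimers at C2 | C#CCO[C@@H](c1cc(OC)c(OC)c(OC)c1)C(OC(=S)n1ccnc1)CO[Si](C)(C)C(C)(C)C
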